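**Plan**

- Retrosynthesis: the C9–O ester bond to p-coumaric acid is cut first, then the C5–C bond of the hydroxypropyl chain (back to C5–H), then O1–C7a of the dihydrofuran, and last C2–C3 (aldol) with the one-carbon homologation that supplies C9.
- Forward: a ring A arylacetyl imide and silylated vanillin are joined at C2–C3, the acyl carbon is reduced to C9 and silylated, the dihydrofuran (the only ring formed) is closed by copper O-arylation, then the C5 chain is attached and C9 is esterified.
- Enabling feature (benzofuran numbering): O1 is attached to ring A at C7a, between C3a and the methoxy-bearing C7. The oxygen already on C2 of an open-chain 2-bromoaryl syn-diol can therefore be joined to C7a without breaking any bond at C2 or C3.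
- Stereochemistry: C2 (R) and C3 (S) both come from one Evans syn-aldol with (R)-4-benzyloxazolidin-2-one; the syn pattern becomes the trans ring and is not touched afterwards.

Key step: step 8

Remark: the target SMILES is read as the (2R,3S)-trans isomer. The descriptor at the aryl-bearing carbon changes from R in the aldol imide to S in the derived diol only because the CIP priorities change; the geometry is the same.

**Step 1**
Reactants: 1 2-bromo-3-methoxybenzaldehyde
Product: 2 2-bromo-1-methoxy-3-(2-methoxyethenyl)benzene (E/Z mixture)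
Conditions: Ph3P(CH2OMe)Cl, KOtBu, THF, 0 °C → rt
Reagents that add atoms: (methoxymethyl)triphenylphosphonium chloride, COC[P+](c1ccccc1)(c1ccccc1)c1ccccc1.[Cl-]
Why: Wittig olefination with the methoxymethylene ylide adds the carbon that becomes C9 and gives an enol ether whose geometry does not matter because the double bond is hydrolysed in the next step.

**Step 2**
Reactants: 2 2-bromo-1-methoxy-3-(2-methoxyethenyl)benzene
Product: 4 (2-bromo-3-methoxyphenyl)acetic acid, via arylacetaldehyde 3 (not isolated)
Conditions: 2 M HCl, THF, 50 °C; then NaClO2, NaH2PO4, 2-methylbut-2-ene, t-BuOH/H2O, 0 °C → rt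
Reagents that add atoms: water, O; sodium chlorite (NaClO2), [Na+].[O-]Cl=O
Why: Acid hydrolysis of the enol ether frees the arylacetaldehyde, and Pinnick oxidation of the crude aldehyde should give the acid without touching the aryl bromide or the benzylic position.

**Step 3**
Reactants: 4 (2-bromo-3-methoxyphenyl)acetic acid; 5 (R)-4-benzyloxazolidin-2-one
Product: 7 (4R)-4-benzyl-3-[2-(2-bromo-3-methoxyphenyl)acetyl]oxazolidin-2-one, via mixed pivalic anhydride 6 (not isolated)
Conditions: PivCl, Et3N, THF, −20 °C; then 5, LiCl, −20 °C → rt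
Reagents that add atoms: none
Why: N-acylation through the mixed anhydride should work because the oxazolidinone, activated by LiCl/Et3N, attacks the unhindered arylacetyl carbonyl and not the pivaloyl carbonyl.

**Step 4**
Reactants: 8 vanillin
Product: 9 3-methoxy-4-(triisopropylsilyloxy)benzaldehyde
Conditions: TIPSCl, imidazole, DMF, rt
Reagents that add atoms: triisopropylsilyl chloride, CC(C)[Si](Cl)(C(C)C)C(C)C
Why: Imidazole-promoted silylation caps the phenol as a bulky silyl ether that tolerates base, borane and mild acid and offers no unhindered aromatic C–H for the later borylation.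

**Step 5**
Reactants: 7 (4R)-4-benzyl-3-[2-(2-bromo-3-methoxyphenyl)acetyl]oxazolidin-2-one; 9 3-methoxy-4-(triisopropylsilyloxy)benzaldehyde
Product: 12 (4R)-4-benzyl-3-[(2R,3R)-2-(2-bromo-3-methoxyphenyl)-3-hydroxy-3-[3-methoxy-4-(triisopropylsilyloxy)phenyl]propanoyl]oxazolidin-2-one, via Z-dibutylboron enolate 10 (not isolated), via dibutylboron aldolate 11 (not isolated)
Conditions: Bu2BOTf, i-Pr2NEt, CH2Cl2, −78 → 0 °C; then 9, −78 → 0 °C; then pH 7 buffer, MeOH, H2O2, 0 °C
Reagents that add atoms: none
Why: In this Evans syn-aldol, soft enolisation gives the Z-boron enolate, which adds to the aldehyde through a closed Zimmerman–Traxler chair in which the dipole-opposed (R)-benzyl auxiliary blocks one enolate face, so both new centres (the later C3 and C2 of the benzofuran) should arise as R and syn to each other.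

**Step 6**
Reactants: 12 the syn-aldol imide
Product: 13 (1R,2S)-2-(2-bromo-3-methoxyphenyl)-1-[3-methoxy-4-(triisopropylsilyloxy)phenyl]propane-1,3-diol
Conditions: LiBH4, MeOH (1 equiv), THF, 0 °C
Reagents that add atoms: none
Why: Reductive cleavage of the N-acyloxazolidinone by borohydride attack at the exocyclic carbonyl gives the primary alcohol and releases the auxiliary, at a temperature low enough to avoid retro-aldol cleavage or epimerisation.

**Step 7**
Reactants: 13 the 1,3-diol
Product: 14 (1R,2S)-2-(2-bromo-3-methoxyphenyl)-3-(tert-butyldimethylsilyloxy)-1-[3-methoxy-4-(triisopropylsilyloxy)phenyl]propan-1-ol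
Conditions: TBSCl (1.05 equiv), imidazole, CH2Cl2, 0 °C
Reagents that add atoms: tert-butyldimethylsilyl chloride, CC(C)(C)[Si](C)(C)Cl
Why: Silylation should be selective for the primary hydroxyl because the secondary benzylic hydroxyl is flanked by two aryl-bearing carbons and reacts far more slowly.

**Step 8**
Reactants: 14 the bromoaryl mono-silylated diol
Product: 15 (2R,3S)-3-(tert-butyldimethylsilyloxymethyl)-7-methoxy-2-[3-methoxy-4-(triisopropylsilyloxy)phenyl]-2,3-dihydrobenzofuran (trans)
Conditions: CuI (10 mol %), 3,4,7,8-tetramethyl-1,10-phenanthroline (20 mol %), Cs2CO3 (2 equiv), toluene, 110 °C, argon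
Reagents that add atoms: none
Why: Cs2CO3 deprotonates the secondary benzylic alcohol, the alkoxide binds monovalent copper carrying the phenanthroline, the copper adds oxidatively into the neighbouring C7a–Br bond, and C(aryl)–O reductive elimination forms O1–C7a. The closest known reaction is the copper-catalysed Ullmann-type O-arylation of aliphatic alcohols with aryl bromides, used intramolecularly to make 2,3-dihydrobenzofurans. The dihydrofuran ring closes in a five-membered exo mode at the aromatic carbon (the departing bromide lies outside the new ring), by way of a six-membered aryl–copper alkoxide chelate. No stereocentre is created: C2 keeps its C–O bond and configuration and C3 is untouched, so the syn-aldol pattern is carried into the trans-(2R,3S) ring. The step needs chemoselectivity for the secondary oxygen, which the silyl cap on the primary oxygen secures (a free primary alkoxide could close its own five-membered ring on C7a), and it needs coupling to outrun hydrodebromination and carbinol oxidation, which intramolecularity and the electron-rich ligand favour. Because no carbonyl group remains after step 6, the base cannot cause retro-aldol cleavage or epimerisation.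

**Step 9**
Reactants: 15 the trans-dihydrobenzofuran
Product: 16 (2R,3S)-3-(tert-butyldimethylsilyloxymethyl)-7-methoxy-2-[3-methoxy-4-(triisopropylsilyloxy)phenyl]-5-(4,4,5,5-tetramethyl-1,3,2-dioxaborolan-2-yl)-2,3-dihydrobenzofuran
Conditions: [Ir(OMe)(cod)]2 (1.5 mol %), 4,4′-di-tert-butyl-2,2′-bipyridine (3 mol %), B2pin2 (1.0 equiv), THF, 65 °C
Reagents that add atoms: bis(pinacolato)diboron, CC1(C)OB(OC1(C)C)B1OC(C)(C)C(C)(C)O1
Why: Iridium-catalysed aromatic C–H borylation is sterically governed and takes place at C–H bonds without an ortho substituent, and C5–H of ring A is the only such bond in 15 (C4–H, C6–H and every C–H of ring G have at least one ortho neighbour).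

**Step 10**
Reactants: 16 the C5 pinacol boronate; 17 allyl bromide
Product: 18 (2R,3S)-5-allyl-3-(tert-butyldimethylsilyloxymethyl)-7-methoxy-2-[3-methoxy-4-(triisopropylsilyloxy)phenyl]-2,3-dihydrobenzofuran
Conditions: Pd(PPh3)4 (5 mol %), K2CO3 (3 equiv), THF/H2O (10:1), 65 °C
Reagents that add atoms: none
Why: In this Suzuki–Miyaura-type allyl–aryl coupling, zerovalent palladium and allyl bromide form a π-allylpalladium bromide that takes the aryl group from the base-activated boronate and reductively eliminates; carbonate is used in place of fluoride to spare the silyl ethers.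

**Step 11**
Reactants: 18 the C5-allyl compound
Product: 20 3-[(2R,3S)-3-(tert-butyldimethylsilyloxymethyl)-7-methoxy-2-[3-methoxy-4-(triisopropylsilyloxy)phenyl]-2,3-dihydrobenzofuran-5-yl]propan-1-ol, via alkylborane 19 (not isolated)
Conditions: 9-BBN, THF, 0 °C → rt; then aq NaOAc, H2O2, 0 °C → rt
Reagents that add atoms: hydrogen peroxide, OO
Why: Hydroboration–oxidation with the bulky 9-BBN places boron on the terminal carbon of the monosubstituted alkene, and the buffered peroxide oxidation gives the primary alcohol without cleaving the aryl silyl ether.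

**Step 12**
Reactants: 20 the primary alcohol
Product: 21 the tert-butyldiphenylsilyl ether of 20, (2R,3S)-5-[3-(tert-butyldiphenylsilyloxy)propyl]-3-(tert-butyldimethylsilyloxymethyl)-7-methoxy-2-[3-methoxy-4-(triisopropylsilyloxy)phenyl]-2,3-dihydrobenzofuran
Conditions: TBDPSCl, imidazole, DMF, rt
Reagents that add atoms: tert-butyldiphenylsilyl chloride, CC(C)(C)[Si](Cl)(c1ccccc1)c1ccccc1
Why: Standard silylation of the only free hydroxyl installs an acid-resistant group, introduced only after the borylation because its phenyl rings would otherwise be borylated.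

**Step 13**
Reactants: 21 the tris-silyl ether
Product: 22 [(2R,3S)-5-[3-(tert-butyldiphenylsilyloxy)propyl]-7-methoxy-2-[3-methoxy-4-(triisopropylsilyloxy)phenyl]-2,3-dihydrobenzofuran-3-yl]methanol
Conditions: CSA (10 mol %), MeOH/CH2Cl2 (1:1), 0 °C
Reagents that add atoms: none
Why: Acid-catalysed methanolysis should remove the primary TBS ether selectively, since the alkyl TBDPS ether and the aryl TIPS ether are far more stable to acid.

**Step 14**
Reactants: 23 p-coumaric acid
Product: 25 (E)-3-[4-(tert-butyldimethylsilyloxy)phenyl]prop-2-enoic acid, via silyl ester 24 (not isolated)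
Conditions: TBSCl (2.5 equiv), imidazole, DMF, rt; then AcOH, THF/H2O, rt
Reagents that add atoms: tert-butyldimethylsilyl chloride, CC(C)(C)[Si](C)(C)Cl
Why: Both acidic hydroxyls are silylated and the very labile silyl ester is then hydrolysed by dilute acid, which leaves the aryl silyl ether in place.

**Step 15**
Reactants: 22 the C9 alcohol; 25 the O-silylated p-coumaric acid
Product: 26 [(2R,3S)-5-[3-(tert-butyldiphenylsilyloxy)propyl]-7-methoxy-2-[3-methoxy-4-(triisopropylsilyloxy)phenyl]-2,3-dihydrobenzofuran-3-yl]methyl (E)-3-[4-(tert-butyldimethylsilyloxy)phenyl]prop-2-enoate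
Conditions: DCC, DMAP (cat.), CH2Cl2, 0 °C → rt
Reagents that add atoms: none
Why: Steglich esterification of the only free hydroxyl with the carbodiimide-activated acid is mild enough to keep the E double bond and all three silyl ethers.

**Step 16**
Reactants: 26 the fully silylated ester
Product: 27 [(2R,3S)-2-(4-hydroxy-3-methoxyphenyl)-5-(3-hydroxypropyl)-7-methoxy-2,3-dihydrobenzofuran-3-yl]methyl (E)-3-(4-hydroxyphenyl)prop-2-enoate (target)
Conditions: HF·pyridine, pyridine, THF, 0 °C → rt
Reagents that add atoms: none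
Why: Global desilylation by buffered HF·pyridine removes the aryl TIPS, aryl TBS and alkyl TBDPS groups as silyl fluorides without hydrolysing the cinnamate ester, isomerising the alkene or touching C2 and C3.

**Compound list**

1 | 2-bromo-3-methoxybenzaldehyde | COc1cccc(C=O)c1Br | starting material
2 | 2-bromo-1-methoxy-3-(2-methoxyethenyl)benzene (E/Z mixture) | COC=Cc1cccc(OC)c1Br | intermediate
3 | (2-bromo-3-methoxyphenyl)acetaldehyde | COc1cccc(CC=O)c1Br | intermediate (not isolated)
4 | (2-bromo-3-methoxyphenyl)acetic acid | COc1cccc(CC(=O)O)c1Br | intermediate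
5 | (R)-4-benzyloxazolidin-2-one | O=C1N[C@H](Cc2ccccc2)CO1 | starting material
6 | (2-bromo-3-methoxyphenyl)acetic pivalic anhydride | COc1cccc(CC(=O)OC(=O)C(C)(C)C)c1Br | intermediate (not isolated)
7 | (4R)-4-benzyl-3-[2-(2-bromo-3-methoxyphenyl)acetyl]oxazolidin-2-one | COc1cccc(CC(=O)N2C(=O)OC[C@H]2Cc2ccccc2)c1Br | intermediate
8 | vanillin | COc1cc(C=O)ccc1O | starting material
9 | 3-methoxy-4-(triisopropylsilyloxy)benzaldehyde | COc1cc(C=O)ccc1O[Si](C(C)C)(C(C)C)C(C)C | intermediate
10 | Z-dibutylboron enolate of 7 | CCCCB(CCCC)O/C(=C\c1cccc(OC)c1Br)N1C(=O)OC[C@H]1Cc1ccccc1 | intermediate (not isolated)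
11 | O-dibutylboryl derivative of 12 (boron aldolate) | COc1cc([C@H](OB(CCCC)CCCC)[C@H](C(=O)N2C(=O)OC[C@H]2Cc2ccccc2)c2cccc(OC)c2Br)ccc1O[Si](C(C)C)(C(C)C)C(C)C | intermediate (not isolated)
12 | (4R)-4-benzyl-3-[(2R,3R)-2-(2-bromo-3-methoxyphenyl)-3-hydroxy-3-[3-methoxy-4-(triisopropylsilyloxy)phenyl]propanoyl]oxazolidin-2-one | COc1cc([C@H](O)[C@H](C(=O)N2C(=O)OC[C@H]2Cc2ccccc2)c2cccc(OC)c2Br)ccc1O[Si](C(C)C)(C(C)C)C(C)C | intermediate
13 | (1R,2S)-2-(2-bromo-3-methoxyphenyl)-1-[3-methoxy-4-(triisopropylsilyloxy)phenyl]propane-1,3-diol | COc1cc([C@H](O)[C@H](CO)c2cccc(OC)c2Br)ccc1O[Si](C(C)C)(C(C)C)C(C)C | intermediate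
14 | (1R,2S)-2-(2-bromo-3-methoxyphenyl)-3-(tert-butyldimethylsilyloxy)-1-[3-methoxy-4-(triisopropylsilyloxy)phenyl]propan-1-ol | COc1cc([C@H](O)[C@H](CO[Si](C)(C)C(C)(C)C)c2cccc(OC)c2Br)ccc1O[Si](C(C)C)(C(C)C)C(C)C | intermediate (key-step precursor)
15 | (2R,3S)-3-(tert-butyldimethylsilyloxymethyl)-7-methoxy-2-[3-methoxy-4-(triisopropylsilyloxy)phenyl]-2,3-dihydrobenzofuran | COc1cc([C@@H]2Oc3c(OC)cccc3[C@H]2CO[Si](C)(C)C(C)(C)C)ccc1O[Si](C(C)C)(C(C)C)C(C)C | intermediate (key-step product)
16 | 5-(4,4,5,5-tetramethyl-1,3,2-dioxaborolan-2-yl) derivative of 15 | COc1cc([C@@H]2Oc3c(OC)cc(B4OC(C)(C)C(C)(C)O4)cc3[C@H]2CO[Si](C)(C)C(C)(C)C)ccc1O[Si](C(C)C)(C(C)C)C(C)C | intermediate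
17 | allyl bromide | C=CCBr | starting material
18 | 5-allyl derivative of 15 | COc1cc([C@@H]2Oc3c(OC)cc(CC=C)cc3[C@H]2CO[Si](C)(C)C(C)(C)C)ccc1O[Si](C(C)C)(C(C)C)C(C)C | intermediate
19 | B-[3-(benzofuran-5-yl)propyl]-9-borabicyclo[3.3.1]nonane adduct of 18 | COc1cc([C@@H]2Oc3c(OC)cc(CCCB4C5CCCC4CCC5)cc3[C@H]2CO[Si](C)(C)C(C)(C)C)ccc1O[Si](C(C)C)(C(C)C)C(C)C | intermediate (not isolated)
20 | 3-[(2R,3S)-3-(tert-butyldimethylsilyloxymethyl)-7-methoxy-2-[3-methoxy-4-(triisopropylsilyloxy)phenyl]-2,3-dihydrobenzofuran-5-yl]propan-1-ol | COc1cc([C@@H]2Oc3c(OC)cc(CCCO)cc3[C@H]2CO[Si](C)(C)C(C)(C)C)ccc1O[Si](C(C)C)(C(C)C)C(C)C | intermediate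
21 | tert-butyldiphenylsilyl ether of 20 | COc1cc([C@@H]2Oc3c(OC)cc(CCCO[Si](c4ccccc4)(c4ccccc4)C(C)(C)C)cc3[C@H]2CO[Si](C)(C)C(C)(C)C)ccc1O[Si](C(C)C)(C(C)C)C(C)C | intermediate
22 | [(2R,3S)-5-[3-(tert-butyldiphenylsilyloxy)propyl]-7-methoxy-2-[3-methoxy-4-(triisopropylsilyloxy)phenyl]-2,3-dihydrobenzofuran-3-yl]methanol | COc1cc([C@@H]2Oc3c(OC)cc(CCCO[Si](c4ccccc4)(c4ccccc4)C(C)(C)C)cc3[C@H]2CO)ccc1O[Si](C(C)C)(C(C)C)C(C)C | intermediate
23 | p-coumaric acid | OC(=O)/C=C/c1ccc(O)cc1 | starting material
24 | tert-butyldimethylsilyl (E)-3-[4-(tert-butyldimethylsilyloxy)phenyl]prop-2-enoate | CC(C)(C)[Si](C)(C)OC(=O)/C=C/c1ccc(O[Si](C)(C)C(C)(C)C)cc1 | intermediate (not isolated)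
25 | (E)-3-[4-(tert-butyldimethylsilyloxy)phenyl]prop-2-enoic acid | OC(=O)/C=C/c1ccc(O[Si](C)(C)C(C)(C)C)cc1 | intermediate
26 | [(2R,3S)-5-[3-(tert-butyldiphenylsilyloxy)propyl]-7-methoxy-2-[3-methoxy-4-(triisopropylsilyloxy)phenyl]-2,3-dihydrobenzofuran-3-yl]methyl (E)-3-[4-(tert-butyldimethylsilyloxy)phenyl]prop-2-enoate | COc1cc([C@@H]2Oc3c(OC)cc(CCCO[Si](c4ccccc4)(c4ccccc4)C(C)(C)C)cc3[C@H]2COC(=O)/C=C/c2ccc(O[Si](C)(C)C(C)(C)C)cc2)ccc1O[Si](C(C)C)(C(C)C)C(C)C | intermediate
27 | [(2R,3S)-2-(4-hydroxy-3-methoxyphenyl)-5-(3-hydroxypropyl)-7-methoxy-2,3-dihydrobenzofuran-3-yl]methyl (E)-3-(4-hydroxyphenyl)prop-2-enoate | COc1cc([C@@H]2Oc3c(OC)cc(CCCO)cc3[C@H]2COC(=O)/C=C/c2ccc(O)cc2)ccc1O | target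

**Step count**

Total: 16 steps. Longest linear sequence: 14 steps (steps 1–3, 5–13, 15 and 16); steps 4 and 14 prepare the two side components.

**Steps most likely to fail**

Step 8. Oxidative addition at the bromide, which is flanked on both sides, may be slow, so that hydrodebromination or oxidation of the carbinol competes. A base-induced shift of the TBS group from the primary to the secondary oxygen is also possible, after which the primary alkoxide could close its own five-membered ring on C7a. The fallback sets out from 14 and returns at 15, and it reverses the polarity of the closure. Deprotonation of the carbinol and bromine–lithium exchange (n-BuLi, 2.2 equiv, THF, −78 °C) followed by B(OMe)3 should give the dimethyl arylboronate of 14 F1. This is oxidised in the same flask (H2O2, pH 7 buffer, 0 °C) to the phenol (1R,2S)-3-(tert-butyldimethylsilyloxy)-2-(2-hydroxy-3-methoxyphenyl)-1-[3-methoxy-4-(triisopropylsilyloxy)phenyl]propan-1-ol F2. A catalytic amount of CSA in CH2Cl2 at −20 °C should then ionise the 4-silyloxybenzylic alcohol, and the ring A phenol should add to the cation on the face away from the C3 substituent. This closes O1–C2 and gives trans-15; C3 keeps the configuration from the aldol and dictates that of C2. This route gives up the O1–C7a closure and is meant only as a last resort.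

Step 5. Enolisation of the hindered arylacetyl imide may be incomplete, and retro-aldol equilibration of the electron-rich adduct may erode the syn selectivity. The fallback sets out from 4 and 9 and returns at 13, and it sets the two centres one after the other. Aldehyde 9 is oxidised (NaClO2, NaH2PO4, 2-methylbut-2-ene) to 3-methoxy-4-(triisopropylsilyloxy)benzoic acid F3 and converted with oxalyl chloride and catalytic DMF into 3-methoxy-4-(triisopropylsilyloxy)benzoyl chloride F4. Acid 4 is attached through anhydride 6 to (S)-4-benzyloxazolidin-2-one to give (4S)-4-benzyl-3-[2-(2-bromo-3-methoxyphenyl)acetyl]oxazolidin-2-one F5. The (S)-auxiliary is needed because the chelated lithium enolate reacts on the face opposite to the one used by the boron enolate. The lithium enolate of F5 (LiN(i-Pr)2, THF, −78 °C) should be C-acylated by F4 on the face away from the benzyl group to give the β-keto imide (4S)-4-benzyl-3-[(2R)-2-(2-bromo-3-methoxyphenyl)-3-[3-methoxy-4-(triisopropylsilyloxy)phenyl]-3-oxopropanoyl]oxazolidin-2-one F6, in which allylic strain keeps the α-hydrogen from enolising. Chelation-controlled reduction with Zn(BH4)2 (CH2Cl2, −20 °C) should give the syn-hydroxy imide (4S)-4-benzyl-3-[(2R,3R)-2-(2-bromo-3-methoxyphenyl)-3-hydroxy-3-[3-methoxy-4-(triisopropylsilyloxy)phenyl]propanoyl]oxazolidin-2-one F7. LiBH4 as in step 6 then releases diol 13.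

Step 10. Transmetalation of the electron-rich boronate may be slow, and the allyl double bond may migrate into conjugation with ring A under palladium and base. The fallback sets out from 16 and returns at 20, and it brings in the three carbons at the ester oxidation level. Rhodium-catalysed conjugate addition of 16 to methyl acrylate ([Rh(OH)(cod)]2, dioxane/H2O, 60 °C) should give methyl 3-[(2R,3S)-3-(tert-butyldimethylsilyloxymethyl)-7-methoxy-2-[3-methoxy-4-(triisopropylsilyloxy)phenyl]-2,3-dihydrobenzofuran-5-yl]propanoate F8. Reduction with i-Bu2AlH (CH2Cl2, −78 → 0 °C) then gives alcohol 20, so that steps 10 and 11 are both bypassed.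

**Further compounds**

F1 | step 8 | dimethyl arylboronate of 14 (B(OMe)2 in place of Br, side chain unchanged) | COc1cc([C@H](O)[C@H](CO[Si](C)(C)C(C)(C)C)c2cccc(OC)c2B(OC)OC)ccc1O[Si](C(C)C)(C(C)C)C(C)C
F2 | step 8 | (1R,2S)-3-(tert-butyldimethylsilyloxy)-2-(2-hydroxy-3-methoxyphenyl)-1-[3-methoxy-4-(triisopropylsilyloxy)phenyl]propan-1-ol | COc1cc([C@H](O)[C@H](CO[Si](C)(C)C(C)(C)C)c2cccc(OC)c2O)ccc1O[Si](C(C)C)(C(C)C)C(C)C
F3 | step 5 | 3-methoxy-4-(triisopropylsilyloxy)benzoic acid | COc1cc(C(=O)O)ccc1O[Si](C(C)C)(C(C)C)C(C)C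
F4 | step 5 | 3-methoxy-4-(triisopropylsilyloxy)benzoyl chloride | COc1cc(C(=O)Cl)ccc1O[Si](C(C)C)(C(C)C)C(C)C
F5 | step 5 | (4S)-4-benzyl-3-[2-(2-bromo-3-methoxyphenyl)acetyl]oxazolidin-2-one | COc1cccc(CC(=O)N2C(=O)OC[C@@H]2Cc2ccccc2)c1Br
F6 | step 5 | (4S)-4-benzyl-3-[(2R)-2-(2-bromo-3-methoxyphenyl)-3-[3-methoxy-4-(triisopropylsilyloxy)phenyl]-3-oxopropanoyl]oxazolidin-2-one | COc1cc(C(=O)[C@H](C(=O)N2C(=O)OC[C@@H]2Cc2ccccc2)c2cccc(OC)c2Br)ccc1O[Si](C(C)C)(C(C)C)C(C)C
F7 | step 5 | (4S)-4-benzyl-3-[(2R,3R)-2-(2-bromo-3-methoxyphenyl)-3-hydroxy-3-[3-methoxy-4-(triisopropylsilyloxy)phenyl]propanoyl]oxazolidin-2-one | COc1cc([C@H](O)[C@H](C(=O)N2C(=O)OC[C@@H]2Cc2ccccc2)c2cccc(OC)c2Br)ccc1O[Si](C(C)C)(C(C)C)C(C)C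
F8 | step 10 | methyl 3-[(2R,3S)-3-(tert-butyldimethylsilyloxymethyl)-7-methoxy-2-[3-methoxy-4-(triisopropylsilyloxy)phenyl]-2,3-dihydrobenzofuran-5-yl]propanoate | COc1cc([C@@H]2Oc3c(OC)cc(CCC(=O)OC)cc3[C@H]2CO[Si](C)(C)C(C)(C)C)ccc1O[Si](C(C)C)(C(C)C)C(C)C
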